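The ten-membered carbocycle (C1–C10) is disconnected at C4–C5. The trans C4–C5 oxirane (C3 and C6 trans, methyl C15 cis to C6) is the outer-face epoxide of an (E)-C4=C5 olefin. The key step is therefore a kinetically controlled, stereoretentive ring-closing metathesis that forms C4=C5 and closes the ring in one operation, the E geometry being built beforehand into an acyclic (E)-C3–C4(Me)=CHMe terminus. Its partner is the C5 vinyl group on C6 of the butenolide (7(11)-en-12,6-olide). C8–C9 comes from an aldol union, the cis C1–C2 oxirane is already present, and C10 is a ketone so that no 10(14)-methylene can close a cyclohexene with C5.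

Key step: step 13

Remark: germacrane numbering is used (ring C1–C10; C6 bears the lactone oxygen, C8 the acrylate, C10 the methylene C14, C4 the methyl C15; C11–C13 belong to the lactone); the facial sense of the two reagent-controlled additions (steps 5 and 11) is assumed as written, the antipodal ligand or borane being used if it proves opposite, and 2 is taken as commercially available.

Step 1
Reactants: 1 (2S)-but-3-yn-2-ol; 2 (2E)-1-bromo-2-methylbut-2-ene
Product: 3 (2S,6E)-6-methyloct-6-en-3-yn-2-ol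
Conditions: CuI (10 mol %), K2CO3, DMF, rt
Reagents that add atoms: none
Why: The copper acetylide of the terminal alkyne substitutes the primary allylic bromide at its unhindered CH2 terminus (copper-catalysed alkyne–allyl halide coupling), leaving the E olefin and the carbinol stereocentre untouched.

Step 2
Reactants: 3 (2S,6E)-6-methyloct-6-en-3-yn-2-ol
Product: 4 (2S,3Z,6E)-6-methylocta-3,6-dien-2-ol
Conditions: H2 (1 atm), Pd/CaCO3 poisoned with Pb(OAc)2 (Lindlar catalyst), quinoline, EtOAc, rt
Reagents that add atoms: none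
Why: Lindlar semihydrogenation adds hydrogen syn to the alkyne and stops at the (Z)-alkene, which fixes the cis relationship later carried by the C1–C2 oxirane, while the trisubstituted olefin is not reduced.

Step 3
Reactants: 4 (2S,3Z,6E)-6-methylocta-3,6-dien-2-ol
Product: 5 (1S)-1-{(2R,3S)-3-[(2E)-2-methylbut-2-en-1-yl]oxiran-2-yl}ethan-1-ol
Conditions: Ti(OiPr)4 (20 mol %), t-BuOOH, 4 Å molecular sieves, CH2Cl2, −20 °C
Reagents that add atoms: tert-butyl hydroperoxide, CC(C)(C)OO
Why: Hydroxyl-directed titanium-catalysed epoxidation touches only the allylic double bond and, because A(1,3) strain in the Z-allylic alcohol keeps the carbinol hydrogen in the olefin plane, should deliver oxygen syn to the hydroxyl to give the threo cis-epoxide, so the (S)-carbinol sets C1 and C2 (the minor erythro isomer is removed by chromatography).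

Step 4
Reactants: 5 (1S)-1-{(2R,3S)-3-[(2E)-2-methylbut-2-en-1-yl]oxiran-2-yl}ethan-1-ol
Product: 6 1-{(2S,3S)-3-[(2E)-2-methylbut-2-en-1-yl]oxiran-2-yl}ethan-1-one
Conditions: Dess–Martin periodinane, CH2Cl2, 0 °C to rt
Reagents that add atoms: none
Why: Dess–Martin oxidation turns the relay carbinol into the C10 methyl ketone under non-basic conditions that leave the cis-oxirane and its two stereocentres intact.

Step 5
Reactants: 7 acrolein; 8 tert-butyldimethyl(prop-2-yn-1-yloxy)silane
Product: 9 (3R)-6-[(tert-butyldimethylsilyl)oxy]hex-1-en-4-yn-3-ol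
Conditions: Me2Zn, (S,S)-ProPhenol (20 mol %), Ph3P=O (40 mol %), toluene, 0 °C; aq. NH4Cl
Reagents that add atoms: none
Why: Zinc–ProPhenol-catalysed enantioselective 1,2-addition of the zinc acetylide to the aldehyde sets the future C6 stereocentre by catalyst control.

Step 6
Reactants: 9 (3R)-6-[(tert-butyldimethylsilyl)oxy]hex-1-en-4-yn-3-ol; 10 (2-methylprop-1-en-1-yl)magnesium bromide
Product: 13 (5R)-3-{[(tert-butyldimethylsilyl)oxy]methyl}-5-ethenyl-4-(2-methylprop-1-en-1-yl)furan-2(5H)-one, via oxamagnesole chelate 11 (not isolated), via hydroxy acid magnesium salt 12 (not isolated)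
Conditions: 10 (3.5 equiv), CuI (10 mol %), THF, 0 °C to rt; CO2 (1 atm), −20 °C to rt; aq. NH4Cl, then HCl to pH 3
Reagents that add atoms: carbon dioxide, O=C=O
Why: Copper-catalysed, alkoxide-directed anti-carbomagnesiation places the alkenyl group on the alkyne carbon next to the carbinol (C7) and magnesium on the distal carbon (C11) cis to the alkoxide, so that carboxylation and acidic work-up give the (Z)-γ-hydroxy acid, which lactonizes to the butenolide without touching C6.

Step 7
Reactants: 13 (5R)-3-{[(tert-butyldimethylsilyl)oxy]methyl}-5-ethenyl-4-(2-methylprop-1-en-1-yl)furan-2(5H)-one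
Product: 14 [(5R)-5-ethenyl-4-(2-methylprop-1-en-1-yl)-2-oxo-2,5-dihydrofuran-3-yl]methyl acetate
Conditions: Ac2O, FeCl3 (5 mol %), CH2Cl2, 0 °C
Reagents that add atoms: acetic anhydride, CC(=O)OC(C)=O
Why: Lewis-acid-catalysed acetolysis exchanges the primary silyl ether directly for the C13 acetate, the silicon leaving as its acetate (silyl ether to acetate exchange).

Step 8
Reactants: 14 [(5R)-5-ethenyl-4-(2-methylprop-1-en-1-yl)-2-oxo-2,5-dihydrofuran-3-yl]methyl acetate
Product: 15 [(5R)-5-ethenyl-4-formyl-2-oxo-2,5-dihydrofuran-3-yl]methyl acetate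
Conditions: O3 (1.0 equiv, titrated solution), CH2Cl2, −78 °C; Me2S, −78 °C to rt
Reagents that add atoms: ozone, [O-][O+]=O
Why: One equivalent of ozone at low temperature should cleave the more electron-rich trisubstituted olefin in preference to the allylically deactivated vinyl group and the electron-poor butenolide (chemoselective ozonolysis with reductive work-up), unveiling the C8 aldehyde.

Step 9
Reactants: 16 ethyl 2-(hydroxymethyl)prop-2-enoate
Product: 17 ethyl 2-{[(tert-butyldimethylsilyl)oxy]methyl}prop-2-enoate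
Conditions: t-BuMe2SiCl, imidazole, CH2Cl2, 0 °C to rt
Reagents that add atoms: tert-butylchlorodimethylsilane, CC(C)(C)[Si](C)(C)Cl
Why: Imidazole-promoted silylation masks the primary allylic hydroxyl so that the acid cannot acylate itself later (alcohol silylation).

Step 10
Reactants: 17 ethyl 2-{[(tert-butyldimethylsilyl)oxy]methyl}prop-2-enoate
Product: 18 2-{[(tert-butyldimethylsilyl)oxy]methyl}prop-2-enoic acid
Conditions: LiOH, THF/H2O, 0 °C; 1 M HCl to pH 4
Reagents that add atoms: lithium hydroxide, [Li+].[OH-]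
Why: Saponification of the ethyl ester at low temperature gives the acid while the primary tert-butyldimethylsilyl ether survives mild aqueous base (ester hydrolysis).

Step 11
Reactants: 6 1-{(2S,3S)-3-[(2E)-2-methylbut-2-en-1-yl]oxiran-2-yl}ethan-1-one; 15 [(5R)-5-ethenyl-4-formyl-2-oxo-2,5-dihydrofuran-3-yl]methyl acetate
Product: 20 [(5R)-5-ethenyl-4-{(1S)-1-hydroxy-3-[(2S,3S)-3-((2E)-2-methylbut-2-en-1-yl)oxiran-2-yl]-3-oxopropyl}-2-oxo-2,5-dihydrofuran-3-yl]methyl acetate, via boron enolate 19 (not isolated)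
Conditions: (+)-Ipc2BCl, Et3N, Et2O, 0 °C; then 15, −78 to −20 °C; pH 7 buffer/MeOH
Reagents that add atoms: none
Why: The kinetic diisopinocampheylboron enolate of the methyl ketone adds to the aldehyde through a cyclic boron aldol transition state in which the isopinocampheyl groups select one aldehyde face (reagent-controlled methyl ketone boron aldol), forming C8–C9 and setting C8 as S, the minor C8 epimer being removed by chromatography.

Step 12
Reactants: 20 [(5R)-5-ethenyl-4-{(1S)-1-hydroxy-3-[(2S,3S)-3-((2E)-2-methylbut-2-en-1-yl)oxiran-2-yl]-3-oxopropyl}-2-oxo-2,5-dihydrofuran-3-yl]methyl acetate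
Product: 21 [(5R)-5-ethenyl-4-{(1S)-3-[(2S,3S)-3-((2E)-2-methylbut-2-en-1-yl)oxiran-2-yl]-3-oxo-1-(triethylsilyloxy)propyl}-2-oxo-2,5-dihydrofuran-3-yl]methyl acetate
Conditions: Et3SiCl, imidazole, DMAP (cat.), CH2Cl2, 0 °C
Reagents that add atoms: chlorotriethylsilane, CC[Si](Cl)(CC)CC
Why: Silylation of the C8 hydroxyl removes the only protic group, which the oxophilic Mo alkylidene of the next step would not tolerate (alcohol silylation).

Step 13
Reactants: 21 [(5R)-5-ethenyl-4-{(1S)-3-[(2S,3S)-3-((2E)-2-methylbut-2-en-1-yl)oxiran-2-yl]-3-oxo-1-(triethylsilyloxy)propyl}-2-oxo-2,5-dihydrofuran-3-yl]methyl acetate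
Product: 22 (1S,2S,6R,8S,4E)-13-acetoxy-1,2-epoxy-10-oxo-8-(triethylsilyloxy)-14-norgermacra-4,7(11)-dien-12,6-olide
Conditions: Mo(NC6F5)(CHCMe2Ph)(2,5-Me2C4H2N)(OC6H3-2,6-(2,4,6-iPr3C6H2)2) (15 mol %), toluene (1 mM), 22 to 40 °C, 100 torr
Reagents that add atoms: none
Why: The Mo alkylidene first exchanges with the unhindered C5 vinyl group and then adds across the E-trisubstituted olefin through a molybdacyclobutane whose cycloreversion expels propene and forms C4=C5 (ring-closing olefin metathesis of a diene). The closest known reaction type is kinetically controlled, stereoretentive macrocyclic ring-closing metathesis of stereodefined trisubstituted olefins with Mo monoaryloxide pyrrolide alkylidenes. The ten-membered carbocycle C1–C10 is closed by this [2+2] cycloaddition/cycloreversion sequence at C4=C5. No stereocentre is formed; the stereogenic element is the E double bond, controlled by the substrate olefin: in the metallacycle the departing methyl and the C6 chain both point away from the large aryloxide, so C15, which is cis to the departing methyl, ends cis to C6 and C3 trans to it. The step needs site selectivity and kinetic control: only two olefins can react because C10 is a ketone and the butenolide olefin is tetrasubstituted, the hydroxyl is silylated, and the regenerated ethylidene should not re-open the trisubstituted ring olefin, so the strained E ring is not equilibrated to Z. High dilution and removal of propene suppress oligomerization, and the turn elements (butenolide, cis-oxirane, sp2 C10) pre-fold the chain.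

Step 14
Reactants: 22 (1S,2S,6R,8S,4E)-13-acetoxy-1,2-epoxy-10-oxo-8-(triethylsilyloxy)-14-norgermacra-4,7(11)-dien-12,6-olide
Product: 23 (1S,2S,4R,5R,6S,8S)-13-acetoxy-1,2:4,5-diepoxy-10-oxo-8-(triethylsilyloxy)-14-norgermacr-7(11)-en-12,6-olide
Conditions: dimethyldioxirane, acetone, −40 to 0 °C
Reagents that add atoms: dimethyldioxirane, CC1(C)OO1
Why: Dimethyldioxirane transfers oxygen concertedly and stereospecifically to the only nucleophilic olefin from its outer face, which is syn to the lactone oxygen and anti to C7 in the conformer that keeps H6 in the olefin plane next to the C15 methyl (A(1,3) strain), and this should give the trans (4R,5R)-oxirane (dioxirane epoxidation).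

Step 15
Reactants: 23 (1S,2S,4R,5R,6S,8S)-13-acetoxy-1,2:4,5-diepoxy-10-oxo-8-(triethylsilyloxy)-14-norgermacr-7(11)-en-12,6-olide
Product: 24 (1R,2S,4R,5R,6S,8S)-13-acetoxy-1,2:4,5-diepoxy-8-(triethylsilyloxy)germacra-7(11),10(14)-dien-12,6-olide
Conditions: Zn, CH2Br2, TiCl4 (reagent pre-formed in THF at 0 °C), CH2Cl2, 0 °C to rt; aq. NaHCO3
Reagents that add atoms: dibromomethane, BrCBr
Why: The non-basic gem-dimetallic methylene reagent converts the C10 ketone into the 10(14)-methylene without enolization, epimerization at C6 or attack on lactone and acetate (Takai–Lombardo methylenation).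

Step 16
Reactants: 24 (1R,2S,4R,5R,6S,8S)-13-acetoxy-1,2:4,5-diepoxy-8-(triethylsilyloxy)germacra-7(11),10(14)-dien-12,6-olide
Product: 25 (1R,2S,4R,5R,6S,8S)-13-acetoxy-1,2:4,5-diepoxy-8-hydroxygermacra-7(11),10(14)-dien-12,6-olide
Conditions: HF·pyridine, pyridine, THF, 0 °C
Reagents that add atoms: none
Why: Buffered fluoride cleaves the secondary triethylsilyl ether, the excess pyridine keeping the medium too weakly acidic to open the two oxiranes (fluoride desilylation).

Step 17
Reactants: 25 (1R,2S,4R,5R,6S,8S)-13-acetoxy-1,2:4,5-diepoxy-8-hydroxygermacra-7(11),10(14)-dien-12,6-olide; 18 2-{[(tert-butyldimethylsilyl)oxy]methyl}prop-2-enoic acid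
Product: 26 (1R,2S,4R,5R,6S,8S)-13-acetoxy-8-{2-[(tert-butyldimethylsilyloxy)methyl]prop-2-enoyloxy}-1,2:4,5-diepoxygermacra-7(11),10(14)-dien-12,6-olide
Conditions: DCC, DMAP (cat.), CH2Cl2, 0 °C to rt
Reagents that add atoms: none
Why: Carbodiimide activation with DMAP as acyl-transfer catalyst acylates the C8 hydroxyl with retention of configuration under conditions too weakly basic to deprotonate C6 (Steglich esterification).

Step 18
Reactants: 26 (1R,2S,4R,5R,6S,8S)-13-acetoxy-8-{2-[(tert-butyldimethylsilyloxy)methyl]prop-2-enoyloxy}-1,2:4,5-diepoxygermacra-7(11),10(14)-dien-12,6-olide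
Product: 27 (1R,2S,4R,5R,6S,8S)-13-acetoxy-1,2:4,5-diepoxy-8-[2-(hydroxymethyl)prop-2-enoyloxy]germacra-7(11),10(14)-dien-12,6-olide (CNP0233746.1)
Conditions: HF·pyridine, pyridine, THF, 0 °C to rt
Reagents that add atoms: none
Why: Buffered fluoride removes the primary tert-butyldimethylsilyl ether to release the hydroxymethylacrylate without disturbing esters or oxiranes (fluoride desilylation).

Compound list
1 | (2S)-but-3-yn-2-ol | C[C@H](O)C#C | starting material
2 | (2E)-1-bromo-2-methylbut-2-ene | C/C=C(\C)CBr | starting material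
3 | (2S,6E)-6-methyloct-6-en-3-yn-2-ol | C[C@H](O)C#CC/C(C)=C/C | intermediate
4 | (2S,3Z,6E)-6-methylocta-3,6-dien-2-ol | C[C@H](O)/C=C\C/C(C)=C/C | intermediate
5 | (1S)-1-{(2R,3S)-3-[(2E)-2-methylbut-2-en-1-yl]oxiran-2-yl}ethan-1-ol | C[C@H](O)[C@H]1O[C@H]1C/C(C)=C/C | intermediate
6 | 1-{(2S,3S)-3-[(2E)-2-methylbut-2-en-1-yl]oxiran-2-yl}ethan-1-one | CC(=O)[C@H]1O[C@H]1C/C(C)=C/C | intermediate
7 | acrolein (prop-2-enal) | C=CC=O | starting material
8 | tert-butyldimethyl(prop-2-yn-1-yloxy)silane | C#CCO[Si](C)(C)C(C)(C)C | starting material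
9 | (3R)-6-[(tert-butyldimethylsilyl)oxy]hex-1-en-4-yn-3-ol | C=C[C@@H](O)C#CCO[Si](C)(C)C(C)(C)C | intermediate
10 | (2-methylprop-1-en-1-yl)magnesium bromide | CC(C)=C[Mg]Br | starting material
11 | (5R)-3-{[(tert-butyldimethylsilyl)oxy]methyl}-5-ethenyl-4-(2-methylprop-1-en-1-yl)-2,5-dihydro-1,2-oxamagnesole (cyclic alkenylmagnesium alkoxide) | C=C[C@H]1O[Mg]C(CO[Si](C)(C)C(C)(C)C)=C1C=C(C)C | intermediate (not isolated)
12 | (2Z,4R)-2-{[(tert-butyldimethylsilyl)oxy]methyl}-4-hydroxy-3-(2-methylprop-1-en-1-yl)hexa-2,5-dienoic acid (present as its bromomagnesium salt) | C=C[C@@H](O)/C(C=C(C)C)=C(/CO[Si](C)(C)C(C)(C)C)C(=O)O | intermediate (not isolated)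
13 | (5R)-3-{[(tert-butyldimethylsilyl)oxy]methyl}-5-ethenyl-4-(2-methylprop-1-en-1-yl)furan-2(5H)-one | C=C[C@H]1OC(=O)C(CO[Si](C)(C)C(C)(C)C)=C1C=C(C)C | intermediate
14 | [(5R)-5-ethenyl-4-(2-methylprop-1-en-1-yl)-2-oxo-2,5-dihydrofuran-3-yl]methyl acetate | C=C[C@H]1OC(=O)C(COC(C)=O)=C1C=C(C)C | intermediate
15 | [(5R)-5-ethenyl-4-formyl-2-oxo-2,5-dihydrofuran-3-yl]methyl acetate | C=C[C@H]1OC(=O)C(COC(C)=O)=C1C=O | intermediate
16 | ethyl 2-(hydroxymethyl)prop-2-enoate | C=C(CO)C(=O)OCC | starting material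
17 | ethyl 2-{[(tert-butyldimethylsilyl)oxy]methyl}prop-2-enoate | C=C(CO[Si](C)(C)C(C)(C)C)C(=O)OCC | intermediate
18 | 2-{[(tert-butyldimethylsilyl)oxy]methyl}prop-2-enoic acid | C=C(CO[Si](C)(C)C(C)(C)C)C(=O)O | intermediate
19 | diisopinocampheylboron enolate of 6 (O-borylated enol at C10, methylene C9) | C=C(OB([C@H]1C[C@H]2C[C@@H]([C@@H]1C)C2(C)C)[C@H]1C[C@H]2C[C@@H]([C@@H]1C)C2(C)C)[C@H]1O[C@H]1C/C(C)=C/C | intermediate (not isolated)
20 | [(5R)-5-ethenyl-4-{(1S)-1-hydroxy-3-[(2S,3S)-3-((2E)-2-methylbut-2-en-1-yl)oxiran-2-yl]-3-oxopropyl}-2-oxo-2,5-dihydrofuran-3-yl]methyl acetate | C=C[C@H]1OC(=O)C(COC(C)=O)=C1[C@@H](O)CC(=O)[C@H]1O[C@H]1C/C(C)=C/C | intermediate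
21 | [(5R)-5-ethenyl-4-{(1S)-3-[(2S,3S)-3-((2E)-2-methylbut-2-en-1-yl)oxiran-2-yl]-3-oxo-1-(triethylsilyloxy)propyl}-2-oxo-2,5-dihydrofuran-3-yl]methyl acetate | C=C[C@H]1OC(=O)C(COC(C)=O)=C1[C@@H](O[Si](CC)(CC)CC)CC(=O)[C@H]1O[C@H]1C/C(C)=C/C | intermediate
22 | (1S,2S,6R,8S,4E)-13-acetoxy-1,2-epoxy-10-oxo-8-(triethylsilyloxy)-14-norgermacra-4,7(11)-dien-12,6-olide | CC[Si](CC)(CC)O[C@H]1CC(=O)[C@H]2O[C@H]2C/C(C)=C/[C@H]2OC(=O)C(COC(C)=O)=C12 | intermediate
23 | (1S,2S,4R,5R,6S,8S)-13-acetoxy-1,2:4,5-diepoxy-10-oxo-8-(triethylsilyloxy)-14-norgermacr-7(11)-en-12,6-olide | CC[Si](CC)(CC)O[C@H]1CC(=O)[C@H]2O[C@H]2C[C@@]2(C)O[C@@H]2[C@H]2OC(=O)C(COC(C)=O)=C12 | intermediate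
24 | (1R,2S,4R,5R,6S,8S)-13-acetoxy-1,2:4,5-diepoxy-8-(triethylsilyloxy)germacra-7(11),10(14)-dien-12,6-olide | CC[Si](CC)(CC)O[C@H]1CC(=C)[C@H]2O[C@H]2C[C@@]2(C)O[C@@H]2[C@H]2OC(=O)C(COC(C)=O)=C12 | intermediate
25 | (1R,2S,4R,5R,6S,8S)-13-acetoxy-1,2:4,5-diepoxy-8-hydroxygermacra-7(11),10(14)-dien-12,6-olide | O[C@H]1CC(=C)[C@H]2O[C@H]2C[C@@]2(C)O[C@@H]2[C@H]2OC(=O)C(COC(C)=O)=C12 | intermediate
26 | (1R,2S,4R,5R,6S,8S)-13-acetoxy-8-{2-[(tert-butyldimethylsilyloxy)methyl]prop-2-enoyloxy}-1,2:4,5-diepoxygermacra-7(11),10(14)-dien-12,6-olide | C=C(CO[Si](C)(C)C(C)(C)C)C(=O)O[C@H]1CC(=C)[C@H]2O[C@H]2C[C@@]2(C)O[C@@H]2[C@H]2OC(=O)C(COC(C)=O)=C12 | intermediate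
27 | (1R,2S,4R,5R,6S,8S)-13-acetoxy-1,2:4,5-diepoxy-8-[2-(hydroxymethyl)prop-2-enoyloxy]germacra-7(11),10(14)-dien-12,6-olide (CNP0233746.1) | C=C(CO)C(=O)O[C@H]1CC(=C)[C@H]2O[C@H]2C[C@@]2(C)O[C@@H]2[C@H]2OC(=O)C(COC(C)=O)=C12 | target

Total step count: 18. Longest linear sequence: 12 steps (steps 1–4 or 5–8, then 11–18).

Steps most likely to fail

1. Step 13 (key ring closure). Strain in the E-configured ten-membered ring may slow closure so that intermolecular metathesis takes over. Stereoretention may also be lost by secondary metathesis to the Z ring, or the alkylidene may be consumed by olefination of the C10 ketone. Fallback: from 21 the same C4–C5 bond would be closed under thermodynamic control with the second-generation Hoveyda–Grubbs catalyst (toluene, 1 mM, 80 °C, 1,4-benzoquinone), which should give the less strained (4Z)-macrocycle F1. Syn-dihydroxylation (OsO4 cat., N-methylmorpholine N-oxide, acetone/H2O), expected anti to the allylic C6–O bond of the Z-allylic system (empirical rule for osmylation next to an allylic oxygen), would give the (4R,5S)-diol F2. Mitsunobu cyclodehydration (PPh3, DIAD, toluene) activates the secondary C5 hydroxyl and lets the tertiary C4 hydroxyl displace it with inversion, which turns the syn diol of the Z olefin into the trans oxirane. The route is rejoined at 23.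

2. Step 15 (methylenation of the bis-epoxy ketone). Lewis-acidic titanium or zinc halide species may open one of the two oxiranes (halohydrin formation or transannular attack) faster than methylene is transferred to the hindered C10 carbonyl. Fallback: from 23, Me3SiCH2Li/CeCl3 (THF, −78 °C) would add to the ketone to give the tertiary β-hydroxysilane F3 (both C10 epimers serve). HF·pyridine/pyridine (THF, 0 °C) then brings about acid-promoted Peterson elimination to the 10(14)-methylene and cleaves the triethylsilyl ether in the same operation. The route is rejoined at 25.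

3. Step 6 (carbomagnesiation–carboxylation). The hindered tetrasubstituted alkenylmagnesium chelate may be carboxylated too slowly, so that protonation on work-up gives the diene alcohol instead of the lactone. Fallback: from 9, the same copper-catalysed carbomagnesiation with 10 would be quenched with I2 instead of CO2 to give the (Z)-iodo dienol F4. Palladium-catalysed carbonylative lactonization (PdCl2(PPh3)2, CO 1 atm, K2CO3, THF, 50 °C) then inserts CO into the C–I bond and closes the lactone with the cis hydroxyl. The route is rejoined at 13.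

Further compounds
F1 | step 13 | (1S,2S,6R,8S,4Z)-13-acetoxy-1,2-epoxy-10-oxo-8-(triethylsilyloxy)-14-norgermacra-4,7(11)-dien-12,6-olide | CC[Si](CC)(CC)O[C@H]1CC(=O)[C@H]2O[C@H]2C/C(C)=C\[C@H]2OC(=O)C(COC(C)=O)=C12
F2 | step 13 | (1S,2S,4R,5S,6S,8S)-13-acetoxy-1,2-epoxy-4,5-dihydroxy-10-oxo-8-(triethylsilyloxy)-14-norgermacr-7(11)-en-12,6-olide | CC[Si](CC)(CC)O[C@H]1CC(=O)[C@H]2O[C@H]2C[C@@](C)(O)[C@@H](O)[C@H]2OC(=O)C(COC(C)=O)=C12
F3 | step 15 | (1S,2S,4R,5R,6S,8S)-13-acetoxy-1,2:4,5-diepoxy-10-hydroxy-8-(triethylsilyloxy)-14-(trimethylsilyl)germacr-7(11)-en-12,6-olide (mixture of C10 epimers) | CC[Si](CC)(CC)O[C@H]1CC(O)(C[Si](C)(C)C)[C@H]2O[C@H]2C[C@@]2(C)O[C@@H]2[C@H]2OC(=O)C(COC(C)=O)=C12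
F4 | step 6 | (3R,4Z)-6-[(tert-butyldimethylsilyl)oxy]-5-iodo-4-(2-methylprop-1-en-1-yl)hexa-1,4-dien-3-ol | C=C[C@@H](O)/C(C=C(C)C)=C(\I)CO[Si](C)(C)C(C)(C)C
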